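(The earlier runs and the new flask stem from a simulated flask with constants of no real substance; scatter was added.)

In a one-step world where electrophile meets free base, the rate follows the base, so amber, with 2.4 equiv of base, has to run 1.41 times as fast as ochre, with 1.7 equiv.

common to all: electrophile 0.021 M; gas 1.9 mM (held)

|  | free base | scavenger | remark | time |
|---|---|---|---|---|
| ochre | 1.7 equiv | 0.50 equiv (fed, over 3.0 min) | run made earlier; the fed solution adds 0.25 times the starting volume |  |
| amber | 2.4 equiv | 0.50 equiv (fed, over 3.0 min) | run made earlier; the fed solution adds 0.25 times the starting volume |  |
| elm | 1.20 equiv | 0.500 equiv (fed, over 3.0 min) | the fed solution adds 0.25 times the starting volume | 1.0 h |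
| maple | 1.60 equiv | 0.500 equiv (fed, over 3.0 min) | the fed solution adds 0.25 times the starting volume | 1.0 h |

| run | time / min | electrophile / % | product / % |
|---|---|---|---|
| ochre | 3.00 | 91.2 | 8.3 |
| ochre | 6.00 | 82.1 | 18.1 |
| ochre | 12.0 | 62.9 | 36.8 |
| ochre | 20.0 | 41.3 | 59.8 |
| ochre | 40.0 | 6.7 | 94.7 |
| amber | 4.00 | 89.1 | 11.7 |
| amber | 10.0 | 69.5 | 30.9 |
| amber | 20.0 | 42.0 | 58.6 |
| amber | 30.0 | 19.7 | 80.3 |
| amber | 40.0 | 6.5 | 93.6 |

(standard deviation of a reading: 0.5 percentage points)

- amounts and yields of acid set free count idle adduct too
- charges are per starting volume, the dose included; the dosed solution carries all of it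
- at the start none of nucleophile is dissolved
- what was read earlier has a scatter of 0.5 percentage points, one standard deviation
- steps thought possible: electrophile + nucleophile -> acid set free + product; nucleophile + acid set free <-> protonated nucleophile; acid set free + free base <-> salt of the base; acid set free + free base <-> idle adduct; acid set free + scavenger -> scavenged by-product; gas <-> nucleophile

1. part of the electrophile that has reacted at the end, elm
2. part of the electrophile that has reacted at the end, maple
3. what raising the equivalents of free base from its lowest to its highest value here does to the part of the electrophile that has reacted (changes below 5 percentage points count as none) (no change / it falls / it rises)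

The readings refuse that ratio. At 20.0 min ochre holds 41.3 % of its electrophile and amber 42.0 %, a gap of 0.7 percentage points, less than twice the scatter of 0.5 points, and at 40.0 min they hold 6.7 % and 6.5 %. So the two flasks end alike, on one clock that the extra base does not visibly change. That clock can be read by counting turnovers. [electrophile] first falls almost in a straight line, near zero order, and then it bends into a tail. The reckoning here treats the straight stretch as a steady supply of nucleophile from the held gas.

Take the clearing time as the turnover time multiplied by the part consumed, plus a tail time multiplied by the natural logarithm of charge over remainder. Ochre's last two readings give a tail time of 6.33 min and 24.5 min for the turnover time, the minutes the steady supply needs to turn over one charge of electrophile. As a check, ochre's reading at 12.0 min reckons to 12.0 min.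

Elm and maple get 1.0 h, which is 2.45 turnover times. Their base charges lie below those tried, yet even elm's 1.20 equiv exceeds the one equivalent of acid a full charge can set free. Taking the clock as unchanged, the 5.61 tail times after the turnover time leave 0.368 %, so this reckoning gives 99.6 % reacted in both.

The forecast gives 98.8 % (94 % to 99.9 %) for elm, 99.3 % (97 % to 99.9 %) for maple, and no change: “Going from 1.7 to 2.4 equiv of base changes nothing, so the base is not rate-controlling while it is in excess.” Its elm figure lies lower than the reckoning here.

The flasks give 99.6 % for elm and 99.6 % for maple, so the trend is no change, a change of 0 points.

    electrophile + nucleophile → acid set free + product (k = 81.0 M⁻¹ min⁻¹)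
    nucleophile + acid set free ⇌ protonated nucleophile, settled at all times (K = 9.30 × 10⁵ M⁻¹)
    acid set free + free base ⇌ salt of the base (K = 43.0 M⁻¹, k = 32.0 M⁻¹ min⁻¹)
    acid set free + free base ⇌ idle adduct, settled at all times (K = 150 M⁻¹)
    acid set free + scavenger → scavenged by-product (k = 15.0 M⁻¹ min⁻¹)
    gas ⇌ nucleophile, rate k6*(csat - [nucleophile]) (kL = 0.770 min⁻¹)

The neighbour is elm with its electrophile raised to 0.053 M, the equivalents and the time held. With the supply per litre taken as unchanged, the turnover time grows with the charge to 61.9 min, longer than the 1.0 h allowed. Elm's own answer has already moved by 5 points at 0.0389 M. The neighbour has 83.6 % reacted at 1.00 h, a point for which the clearing time reckons to 63.6 min, and 16 % of its electrophile remains.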